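The α-acyloxy ketone of ring C (O–C3–C4=O, with C4 bonded to ring A) is read as a rearranged enol ester epoxide. Ring C is therefore traced to a 4-acyloxy-2H-chromene, and its C3=C4 bond to ring-closing metathesis. The key step joins the inner vinyl carbon (C3) of an enantioenriched aryl 1-phenylallyl ether to the oxygen-bearing carbon (C4) of a 1-arylvinyl (S)-2-methylbutanoate made from an acetophenone. It closes ring C, expels ethylene and parks the final ester on O4. One oxygen transfer anti to the C2 phenyl group and an O4-to-O3 acyl shift then set C3 and reveal the ketone.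

Key step: step 3

Assumption: compounds 1, 2 and 5 are taken as catalogue chemicals, flavonoid numbering (O1, C2, C3, C4, C4a to C8a) is used throughout, and the phosphoramidite antipode in step 1 is the one that delivers the (S)-ether.

Step 1
Reactants: 1 1-[2,4-bis(benzyloxy)-6-hydroxyphenyl]ethan-1-one; 2 (E)-cinnamyl methyl carbonate
Product: 4 1-[2,4-bis(benzyloxy)-6-{[(1S)-1-phenylprop-2-en-1-yl]oxy}phenyl]ethan-1-one, via sodium phenoxide 3 (not isolated)
Conditions: NaH (1.0 equiv), THF, 0 °C; then 2, [Ir(cod)Cl]2 (2 mol %), BINOL-derived N,N-bis(1-phenylethyl)phosphoramidite (4 mol %, pre-activated with n-PrNH2), THF, rt to 50 °C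
Reagents that add atoms: none
Why: Iridium-catalysed asymmetric allylic etherification, in which the aryloxide attacks the substituted terminus of the π-allyliridium complex anti to the metal, so the branched ether should form and the ligand sets C2 (S here, R in the target only because the CIP ranks of phenyl and C3 swap later).

Step 2
Reactants: 4 1-[2,4-bis(benzyloxy)-6-{[(1S)-1-phenylprop-2-en-1-yl]oxy}phenyl]ethan-1-one; 5 (S)-2-methylbutanoic anhydride
Product: 7 1-[2,4-bis(benzyloxy)-6-{[(1S)-1-phenylprop-2-en-1-yl]oxy}phenyl]ethenyl (2S)-2-methylbutanoate, via potassium enolate 6 (not isolated)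
Conditions: KHMDS (1.0 equiv), THF/DMPU, −78 °C; then cannulated into 5 (2 equiv), THF, −78 °C; cold aq. NaHCO3
Reagents that add atoms: none
Why: Enol ester formation by O-acylation of a dissociated potassium enolate with an anhydride, where only the methyl group is enolisable, the hard acyl donor and inverse addition favour O over C attack, and the low temperature protects the α-stereocentre of the acyl group.

Step 3
Reactants: 7 1-[2,4-bis(benzyloxy)-6-{[(1S)-1-phenylprop-2-en-1-yl]oxy}phenyl]ethenyl (2S)-2-methylbutanoate
Product: 8 (2S)-5,7-bis(benzyloxy)-2-phenyl-2H-chromen-4-yl (2S)-2-methylbutanoate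
Conditions: second-generation Ru metathesis catalyst (NHC, chelating 2-isopropoxybenzylidene; 5–10 mol %), 1,4-benzoquinone (10 mol %), toluene (0.01 M), 60 °C, argon sparge, light excluded
Reagents that add atoms: none
Why: Ring-closing metathesis: the ruthenium alkylidene loads onto the monosubstituted allylic alkene, the resulting Ru=C3 carbene adds [2+2] to the 1,1-disubstituted enol ester alkene with C3 bonding to C4, and cycloreversion releases 8 and Ru=CH2, so ethylene is the only by-product. The closest known reaction types are enol ether–ene ring-closing metathesis of ortho-(1-silyloxyvinyl)aryl allyl amines and the closure of α-substituted ortho-vinylaryl allyl ethers to 4-substituted 2H-chromenes. Ring C closes as an unstrained six-membered ring with both alkene carbons endocyclic, and the ortho relation of the two arms on ring A keeps them within reach. No stereocentre is formed; C2 and the acyl α-carbon are spectators under neutral conditions, and exclusion of light and moderate temperature guard C2 against reversible 6π opening of the 2H-chromene. The step needs initiation at the allyl arm and not at the enol ester, which the steric and electronic deactivation of the latter secures and which also avoids an acyloxy-stabilised carbene on ruthenium. It further needs the allyl ether not to isomerise, for which benzoquinone traps ruthenium hydrides.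

Step 4
Reactants: 8 (2S)-5,7-bis(benzyloxy)-2-phenyl-2H-chromen-4-yl (2S)-2-methylbutanoate
Product: 10 (2R,3R)-5,7-bis(benzyloxy)-4-oxo-2-phenylchroman-3-yl (2S)-2-methylbutanoate, via enol ester epoxide 9 (not isolated)
Conditions: DMDO (1.2 equiv, acetone), CH2Cl2, −20 to 0 °C; then TsOH (10 mol %), CH2Cl2, 0 °C
Reagents that add atoms: dimethyldioxirane, CC1(C)OO1
Why: Epoxidation of the electron-rich enol ester anti to the C2 phenyl group followed by acid-catalysed enol ester epoxide rearrangement, in which the C4–O epoxide bond ionises (cation stabilised by ring A and the acyloxy oxygen) while the C3 oxygen keeps its bond and takes over the acyl group through a five-membered orthoester, giving the C4 ketone and the 2,3-trans (3R) ester with retention.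

Step 5
Reactants: 10 (2R,3R)-5,7-bis(benzyloxy)-4-oxo-2-phenylchroman-3-yl (2S)-2-methylbutanoate
Product: 11 (2R,3R)-5,7-dihydroxy-4-oxo-2-phenylchroman-3-yl (2S)-2-methylbutanoate (target)
Conditions: H2 (1 atm), 10 % Pd/C, EtOAc, rt
Reagents that add atoms: none
Why: Hydrogenolysis of the two aryl benzyl ethers under neutral conditions, which is routinely compatible with the C2–O1 bond, the ketone and a 3-acyloxy group in dihydroflavonols and avoids any base that could enolise C3 or open ring C.

Compound list
1 | 1-[2,4-bis(benzyloxy)-6-hydroxyphenyl]ethan-1-one | CC(=O)c1c(O)cc(OCc2ccccc2)cc1OCc1ccccc1 | starting material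
2 | (E)-cinnamyl methyl carbonate | COC(=O)OC/C=C/c1ccccc1 | starting material
3 | sodium 2-acetyl-3,5-bis(benzyloxy)phenoxide | CC(=O)c1c([O-])cc(OCc2ccccc2)cc1OCc1ccccc1.[Na+] | intermediate
4 | 1-[2,4-bis(benzyloxy)-6-{[(1S)-1-phenylprop-2-en-1-yl]oxy}phenyl]ethan-1-one | C=C[C@H](Oc1cc(OCc2ccccc2)cc(OCc2ccccc2)c1C(C)=O)c1ccccc1 | intermediate
5 | (S)-2-methylbutanoic anhydride | CC[C@H](C)C(=O)OC(=O)[C@@H](C)CC | starting material
6 | potassium enolate of 4 | C=C([O-])c1c(OCc2ccccc2)cc(OCc2ccccc2)cc1O[C@@H](C=C)c1ccccc1.[K+] | intermediate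
7 | 1-[2,4-bis(benzyloxy)-6-{[(1S)-1-phenylprop-2-en-1-yl]oxy}phenyl]ethenyl (2S)-2-methylbutanoate | CC[C@H](C)C(=O)OC(=C)c1c(OCc2ccccc2)cc(OCc2ccccc2)cc1O[C@@H](C=C)c1ccccc1 | intermediate
8 | (2S)-5,7-bis(benzyloxy)-2-phenyl-2H-chromen-4-yl (2S)-2-methylbutanoate | CC[C@H](C)C(=O)OC1=C[C@@H](c2ccccc2)Oc2cc(OCc3ccccc3)cc(OCc3ccccc3)c21 | intermediate
9 | (2R,3R,4R)-5,7-bis(benzyloxy)-3,4-epoxy-2-phenylchroman-4-yl (2S)-2-methylbutanoate (epoxide oxygen trans to the C2 phenyl) | CC[C@H](C)C(=O)O[C@@]12O[C@@H]1[C@@H](c1ccccc1)Oc1cc(OCc3ccccc3)cc(OCc3ccccc3)c12 | intermediate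
10 | (2R,3R)-5,7-bis(benzyloxy)-4-oxo-2-phenylchroman-3-yl (2S)-2-methylbutanoate | CC[C@H](C)C(=O)O[C@H]1C(=O)c2c(OCc3ccccc3)cc(OCc3ccccc3)cc2O[C@@H]1c1ccccc1 | intermediate
11 | (2R,3R)-5,7-dihydroxy-4-oxo-2-phenylchroman-3-yl (2S)-2-methylbutanoate | CC[C@H](C)C(=O)O[C@H]1C(=O)c2c(O)cc(O)cc2O[C@@H]1c1ccccc1 | target

Total step count: 5. Longest linear sequence: 5 steps (1 to 11).

Steps most likely to fail

Step 3. The doubly ortho-flanked, 1,1-disubstituted enol ester alkene may enter the metallacyclobutane too slowly. Catalyst decay, chelation of ruthenium by the ester carbonyl, isomerisation of the allyl ether or thermal erosion of C2 could then take over. The fallback sets out from 4 and changes both the group on O4 and the order of events.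
- Soft enolisation (TBSOTf, Et3N, CH2Cl2, 0 °C) should give the tert-butyldimethylsilyl enol ether F1.
- Its more electron-rich alkene is the established partner of enol ether–ene metathesis (second-generation Ru catalyst, CH2Cl2, reflux) and should close to the 4-silyloxy-2H-chromene F2.
- Rubottom oxidation (DMDO, CH2Cl2, −20 °C) via the silyloxy epoxide F3, followed by HF·pyridine, should give the trans 3-hydroxyflavanone F4.
- Acylation with 5 (DMAP cat., pyridine, CH2Cl2, 0 °C) comes back to the route at 10.

This path also bypasses step 2.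

Step 1. The chelated 2-acylaryloxide may attack sluggishly. Because it is also a fair leaving group, reversible ionisation of the product on iridium may erode the branched selectivity and the enantiomeric purity. The fallback sets out from 1 and takes C2 from a commercial chiral alcohol instead of a catalyst.
- Mitsunobu reaction with (R)-3-chloro-1-phenylpropan-1-ol (PPh3, DIAD, THF, 0 °C) should give, with inversion, the (S)-chloro ether F5.
- Displacement with PhSeNa (PhSeSePh, NaBH4, EtOH) should give the selenide F6.
- Oxidation (H2O2, pyridine, CH2Cl2, 0 °C to rt) via the selenoxide F7 and syn elimination comes back to the route at 4.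

This material also serves to check the sense of induction of step 1.

Step 4. Oxygen transfer may show poor facial selectivity. Part of the epoxide may also leak into the invertive 1,2-acyloxy shift, and either process would erode the 2,3-trans relationship. The fallback sets out from 8 and replaces the epoxide and acyl shift by osmylation.
- OsO4 (cat.) with NMO in acetone/water is bulkier and should add anti to the 2-phenyl group, as it does with flav-3-enes.
- The resulting hemiketal ester F8 should lose the acid to give the 3-hydroxyflavanone F4 without the C3–O bond ever being broken.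
- Re-acylation with 5 (DMAP cat., pyridine, CH2Cl2, 0 °C) comes back to the route at 10.

Further compounds
F1 | step 3 | tert-butyl({1-[2,4-bis(benzyloxy)-6-{[(1S)-1-phenylprop-2-en-1-yl]oxy}phenyl]ethenyl}oxy)dimethylsilane | C=C(O[Si](C)(C)C(C)(C)C)c1c(OCc2ccccc2)cc(OCc2ccccc2)cc1O[C@@H](C=C)c1ccccc1
F2 | step 3 | {[(2S)-5,7-bis(benzyloxy)-2-phenyl-2H-chromen-4-yl]oxy}(tert-butyl)dimethylsilane | CC(C)(C)[Si](C)(C)OC1=C[C@@H](c2ccccc2)Oc2cc(OCc3ccccc3)cc(OCc3ccccc3)c21
F3 | step 3 | (2R,3R,4R)-5,7-bis(benzyloxy)-4-[(tert-butyldimethylsilyl)oxy]-3,4-epoxy-2-phenylchroman | CC(C)(C)[Si](C)(C)O[C@@]12O[C@@H]1[C@@H](c1ccccc1)Oc1cc(OCc3ccccc3)cc(OCc3ccccc3)c12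
F4 | step 3 | (2R,3R)-5,7-bis(benzyloxy)-3-hydroxy-2-phenylchroman-4-one | O[C@H]1C(=O)c2c(OCc3ccccc3)cc(OCc3ccccc3)cc2O[C@@H]1c1ccccc1
F5 | step 1 | 1-[2,4-bis(benzyloxy)-6-{[(1S)-3-chloro-1-phenylpropyl]oxy}phenyl]ethan-1-one | CC(=O)c1c(OCc2ccccc2)cc(OCc2ccccc2)cc1O[C@@H](CCCl)c1ccccc1
F6 | step 1 | 1-[2,4-bis(benzyloxy)-6-{[(1S)-1-phenyl-3-(phenylselanyl)propyl]oxy}phenyl]ethan-1-one | CC(=O)c1c(OCc2ccccc2)cc(OCc2ccccc2)cc1O[C@@H](CC[Se]c1ccccc1)c1ccccc1
F7 | step 1 | 1-[2,4-bis(benzyloxy)-6-{[(1S)-1-phenyl-3-(phenylseleninyl)propyl]oxy}phenyl]ethan-1-one | CC(=O)c1c(OCc2ccccc2)cc(OCc2ccccc2)cc1O[C@@H](CC[Se](=O)c1ccccc1)c1ccccc1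
F8 | step 4 | (2R,3R,4R)-5,7-bis(benzyloxy)-3,4-dihydroxy-2-phenylchroman-4-yl (2S)-2-methylbutanoate | CC[C@H](C)C(=O)O[C@@]1(O)[C@H](O)[C@@H](c2ccccc2)Oc2cc(OCc3ccccc3)cc(OCc3ccccc3)c21
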